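**Plan**

- Ring numbering used throughout: C1 (2-methylbutanoyl; side-chain carbons C1′ and C2′), C2 (OH), C3 (CH3), C4 (O-geranyl), C5 (acetyl), C6 (OH). The enabling feature is the ortho pair C4–O / C5–C(=O)CH3 on the benzene ring with the C6 oxygen beside C5: a C4≡C5 aryne inserting into the C–O bond of acetic acid delivers exactly this pair, and the oxygen it creates is the only unprotected one.
- Retrosynthetic cuts, in order: O4–geranyl; C4–O together with C5–C(acetyl) (aryne plus acetic acid); C4–Si and C5–O of the silyl triflate (earlier C4–Br and C5–B); C1–C1′ (aryllithium plus aldehyde).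
- Forward: no ring is formed; the benzene ring comes with 4-methylresorcinol. The side chain is joined at C1 first (as a silylated carbinol), then oxygen at C5, bromine then silicon at C4, triflate, aryne insertion, geranylation, carbinol-to-ketone oxidation and acetal removal.
- Stereochemistry: C2′ (R) is bought with (2R)-2-methylbutanoic acid. It stays next to a carbinol, not a carbonyl, through every basic step and becomes α to the ketone only in step 12. The 2E alkene comes with geranyl bromide.

Key step: step 9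

Assumption: the carbinol carbon C1′ made in step 4 is carried as both epimers (no descriptor in the SMILES) because it ends as the C1 ketone; (2R)-2-methylbutanoic acid of high enantiomeric purity is taken as purchasable.

**Route**

Step 1
Reactants: 1 (2R)-2-methylbutanoic acid
Product: 2 (2R)-2-methylbutan-1-ol
Conditions: LiAlH4, Et2O, 0 °C → reflux; H2O; distil
Reagents that add atoms: none
Why: Hydride reduction of the carboxylic acid runs through the carboxylate and aluminate without enolising C2, so the alcohol keeps the R configuration.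

Step 2
Reactants: 2 (2R)-2-methylbutan-1-ol
Product: 3 (2R)-2-methylbutanal
Conditions: TEMPO (cat.), KBr (cat.), NaOCl, NaHCO3 buffer, CH2Cl2–H2O, 0 °C; distilled and used at once
Reagents that add atoms: none
Why: Nitroxyl-catalysed hypochlorite (oxoammonium) oxidation of a primary alcohol stops at the aldehyde in the buffered two-phase system at 0 °C, and the short, nearly neutral contact should leave the α-centre intact.

Step 3
Reactants: 4 4-methylbenzene-1,3-diol (4-methylresorcinol)
Product: 5 2,4-bis(methoxymethoxy)-1-methylbenzene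
Conditions: NaH, MOMCl, DMF, 0 °C → rt
Reagents that add atoms: chloromethyl methyl ether (MOMCl), COCCl
Why: Double Williamson etherification of the two phenoxides with the reactive α-chloro ether installs the acetals that later direct both ring metalations.

Step 4
Reactants: 5 2,4-bis(methoxymethoxy)-1-methylbenzene; 3 (2R)-2-methylbutanal
Product: 7 (2R)-1-[2,6-bis(methoxymethoxy)-3-methylphenyl]-2-methylbutan-1-ol (both C1′ epimers), via aryllithium 6 (not isolated)
Conditions: n-BuLi, THF, 0 °C; then 3, −78 °C → 0 °C; H2O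
Reagents that add atoms: none
Why: Directed ortho-metalation removes the proton between the two OMOM groups (doubly coordinated, most acidic site), and the aryllithium adds 1,2 to the aldehyde at −78 °C faster than it enolises it; the new carbinol centre is uncontrolled and irrelevant, and C2′ stays R.

Step 5
Reactants: 7 (2R)-1-[2,6-bis(methoxymethoxy)-3-methylphenyl]-2-methylbutan-1-ol
Product: 8 {[(2R)-1-[2,6-bis(methoxymethoxy)-3-methylphenyl]-2-methylbutyl]oxy}(tert-butyl)dimethylsilane
Conditions: TBSOTf, 2,6-lutidine, CH2Cl2, −78 → 0 °C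
Reagents that add atoms: tert-butyldimethylsilyl trifluoromethanesulfonate (TBSOTf), CC(C)(C)[Si](C)(C)OS(=O)(=O)C(F)(F)F
Why: Silyl triflate with 2,6-lutidine is the standard O-silylation for a hindered secondary alcohol, and cold buffered conditions should spare the aryl MOM ethers.

Step 6
Reactants: 8 {[(2R)-1-[2,6-bis(methoxymethoxy)-3-methylphenyl]-2-methylbutyl]oxy}(tert-butyl)dimethylsilane
Product: 11 3-[(2R)-1-{[tert-butyl(dimethyl)silyl]oxy}-2-methylbutyl]-2,4-bis(methoxymethoxy)-5-methylphenol, via C5-aryllithium 9 (not isolated), via dimethyl arylboronate 10 (not isolated)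
Conditions: s-BuLi, TMEDA, THF, −78 °C; B(OMe)3, −78 °C → rt; 30% H2O2, aq NaOH, 0 °C
Reagents that add atoms: hydrogen peroxide, OO
Why: With C1 blocked, directed ortho-metalation by the C6 OMOM group takes the only ring proton next to an oxygen (C5–H; C4–H is meta to both ethers), and borylation followed by boronate oxidation (1,2-aryl shift from boron to oxygen) gives the phenol.

Step 7
Reactants: 11 3-[(2R)-1-{[tert-butyl(dimethyl)silyl]oxy}-2-methylbutyl]-2,4-bis(methoxymethoxy)-5-methylphenol
Product: 12 2-bromo-5-[(2R)-1-{[tert-butyl(dimethyl)silyl]oxy}-2-methylbutyl]-4,6-bis(methoxymethoxy)-3-methylphenol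
Conditions: NBS, CH2Cl2, −78 → 0 °C, dark
Reagents that add atoms: N-bromosuccinimide, O=C1CCC(=O)N1Br
Why: Electrophilic aromatic bromination can only go to C4, the single free ring position, which is ortho to the phenol hydroxyl.

Step 8
Reactants: 12 2-bromo-5-[(2R)-1-{[tert-butyl(dimethyl)silyl]oxy}-2-methylbutyl]-4,6-bis(methoxymethoxy)-3-methylphenol
Product: 16 3-[(2R)-1-{[tert-butyl(dimethyl)silyl]oxy}-2-methylbutyl]-2,4-bis(methoxymethoxy)-5-methyl-6-(trimethylsilyl)phenyl trifluoromethanesulfonate, via trimethylsilyl ether 13 (not isolated), via C4-aryllithium 14 (not isolated), via lithium phenoxide 15 (not isolated)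
Conditions: HMDS, THF, 65 °C, evaporate; n-BuLi, THF, −100 → −78 °C; Tf2O, −100 → −78 °C; aq NaHCO3
Reagents that add atoms: hexamethyldisilazane, C[Si](C)(C)N[Si](C)(C)C; trifluoromethanesulfonic anhydride, O=S(=O)(OS(=O)(=O)C(F)(F)F)C(F)(F)F
Why: O-silylation, bromine–lithium exchange, 1,3-retro-Brook shift of silicon from oxygen to the lithiated C4 and triflation of the resulting phenoxide is the standard one-flask route from ortho-bromophenols to ortho-silylaryl triflates, and it fixes silicon at C4 and triflate at C5 without any regiochemical choice.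

Step 9
Reactants: 16 3-[(2R)-1-{[tert-butyl(dimethyl)silyl]oxy}-2-methylbutyl]-2,4-bis(methoxymethoxy)-5-methyl-6-(trimethylsilyl)phenyl trifluoromethanesulfonate; 17 acetic acid
Product: 20 1-{3-[(2R)-1-{[tert-butyl(dimethyl)silyl]oxy}-2-methylbutyl]-6-hydroxy-2,4-bis(methoxymethoxy)-5-methylphenyl}ethan-1-one, via C4–C5 aryne 18 (not isolated), via arylcesium acetate 19 (not isolated)
Conditions: AcOH (1.1 equiv), CsF (4 equiv), THF, 125 °C, sealed tube
Reagents that add atoms: none
Why: Fluoride attacks the C4 silicon and triflate leaves from C5 to give aryne 18; acetate (made in the flask from acetic acid and CsF) adds through oxygen to C4, and the C5 aryl anion 19 attacks the neighbouring ester carbonyl through a four-membered alkoxide that opens to the C5 methyl ketone and the C4 phenoxide. The closest known reaction type is the fluoride-induced insertion of arynes into the C–O bond of carboxylic acids, which gives ortho-hydroxyaryl ketones in hot THF. No ring is closed and no stereocentre is formed; the four-membered ring is only transient. The step needs oxygen to add at C4 and not at C5, and this should be secured by the C6 OMOM oxygen, which makes C5 the better site for negative charge (inductive stabilisation, aryne distortion) and outweighs the small steric bias of the C3 methyl group. It also needs acyl transfer to beat protonation of the aryl anion, which is helped by the high temperature, by keeping acetic acid near one equivalent so that it is all converted to CsOAc, and by the C3 methyl group pressing the acetoxy group towards C5. C2′ sits next to a silylated carbinol and not a ketone, so the hot basic fluoride medium cannot epimerise it.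

Step 10
Reactants: 20 1-{3-[(2R)-1-{[tert-butyl(dimethyl)silyl]oxy}-2-methylbutyl]-6-hydroxy-2,4-bis(methoxymethoxy)-5-methylphenyl}ethan-1-one; 21 geranyl bromide [(2E)-1-bromo-3,7-dimethylocta-2,6-diene]
Product: 22 1-{3-[(2R)-1-{[tert-butyl(dimethyl)silyl]oxy}-2-methylbutyl]-6-{[(2E)-3,7-dimethylocta-2,6-dien-1-yl]oxy}-2,4-bis(methoxymethoxy)-5-methylphenyl}ethan-1-one
Conditions: K2CO3, DMF, rt → 40 °C
Reagents that add atoms: none
Why: Williamson etherification of the only free phenol (O4) by SN2 at the primary allylic bromide keeps the 2E geometry, and carbonate is too weak to touch the carbinol-level side chain.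

Step 11
Reactants: 22 1-{3-[(2R)-1-{[tert-butyl(dimethyl)silyl]oxy}-2-methylbutyl]-6-{[(2E)-3,7-dimethylocta-2,6-dien-1-yl]oxy}-2,4-bis(methoxymethoxy)-5-methylphenyl}ethan-1-one
Product: 23 1-{6-{[(2E)-3,7-dimethylocta-2,6-dien-1-yl]oxy}-3-[(2R)-1-hydroxy-2-methylbutyl]-2,4-bis(methoxymethoxy)-5-methylphenyl}ethan-1-one
Conditions: TBAF, AcOH, THF, rt → 45 °C
Reagents that add atoms: none
Why: Fluoride-mediated desilylation frees the carbinol; buffering with acetic acid keeps the methyl ketone from aldol chemistry, and aryl MOM ethers and the allyl aryl ether are inert to fluoride.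

Step 12
Reactants: 23 1-{6-{[(2E)-3,7-dimethylocta-2,6-dien-1-yl]oxy}-3-[(2R)-1-hydroxy-2-methylbutyl]-2,4-bis(methoxymethoxy)-5-methylphenyl}ethan-1-one
Product: 24 (2R)-1-{3-acetyl-4-{[(2E)-3,7-dimethylocta-2,6-dien-1-yl]oxy}-2,6-bis(methoxymethoxy)-5-methylphenyl}-2-methylbutan-1-one
Conditions: Dess–Martin periodinane, CH2Cl2, 0 °C → rt
Reagents that add atoms: none
Why: Dess–Martin oxidation converts the hindered benzylic alcohol (both epimers) into the aryl ketone without base and without touching the trisubstituted alkenes, so C2′ becomes α to a carbonyl under non-enolising conditions.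

Step 13
Reactants: 24 (2R)-1-{3-acetyl-4-{[(2E)-3,7-dimethylocta-2,6-dien-1-yl]oxy}-2,6-bis(methoxymethoxy)-5-methylphenyl}-2-methylbutan-1-one
Product: 25 (2R)-1-{3-acetyl-4-{[(2E)-3,7-dimethylocta-2,6-dien-1-yl]oxy}-2,6-dihydroxy-5-methylphenyl}-2-methylbutan-1-one (CNP0106233.1)
Conditions: HCl (cat., about 0.3 M), MeOH–THF, 0 °C → rt, stopped at full conversion
Reagents that add atoms: none
Why: Acid-catalysed transacetalisation to methanol removes both MOM groups; each is ortho to a carbonyl and gives a hydrogen-bonded phenol, so mild acid should suffice and leave the geranyl ether and the α-stereocentre intact.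

**Compound list**

1 | (2R)-2-methylbutanoic acid | CC[C@@H](C)C(=O)O | starting material
2 | (2R)-2-methylbutan-1-ol | CC[C@@H](C)CO | intermediate
3 | (2R)-2-methylbutanal | CC[C@@H](C)C=O | intermediate
4 | 4-methylbenzene-1,3-diol (4-methylresorcinol) | Cc1ccc(O)cc1O | starting material
5 | 2,4-bis(methoxymethoxy)-1-methylbenzene | Cc1ccc(OCOC)cc1OCOC | intermediate
6 | [2,6-bis(methoxymethoxy)-3-methylphenyl]lithium | [Li]c1c(OCOC)ccc(C)c1OCOC | intermediate (not isolated)
7 | (2R)-1-[2,6-bis(methoxymethoxy)-3-methylphenyl]-2-methylbutan-1-ol, both C1′ epimers | CC[C@@H](C)C(O)c1c(OCOC)c(C)ccc1OCOC | intermediate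
8 | {[(2R)-1-[2,6-bis(methoxymethoxy)-3-methylphenyl]-2-methylbutyl]oxy}(tert-butyl)dimethylsilane | CC[C@@H](C)C(O[Si](C)(C)C(C)(C)C)c1c(OCOC)c(C)ccc1OCOC | intermediate
9 | {3-[(2R)-1-{[tert-butyl(dimethyl)silyl]oxy}-2-methylbutyl]-2,4-bis(methoxymethoxy)-5-methylphenyl}lithium | CC[C@@H](C)C(O[Si](C)(C)C(C)(C)C)c1c(OCOC)c(C)cc([Li])c1OCOC | intermediate (not isolated)
10 | dimethyl {3-[(2R)-1-{[tert-butyl(dimethyl)silyl]oxy}-2-methylbutyl]-2,4-bis(methoxymethoxy)-5-methylphenyl}boronate | CC[C@@H](C)C(O[Si](C)(C)C(C)(C)C)c1c(OCOC)c(C)cc(B(OC)OC)c1OCOC | intermediate (not isolated)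
11 | 3-[(2R)-1-{[tert-butyl(dimethyl)silyl]oxy}-2-methylbutyl]-2,4-bis(methoxymethoxy)-5-methylphenol | CC[C@@H](C)C(O[Si](C)(C)C(C)(C)C)c1c(OCOC)c(C)cc(O)c1OCOC | intermediate
12 | 2-bromo-5-[(2R)-1-{[tert-butyl(dimethyl)silyl]oxy}-2-methylbutyl]-4,6-bis(methoxymethoxy)-3-methylphenol | CC[C@@H](C)C(O[Si](C)(C)C(C)(C)C)c1c(OCOC)c(C)c(Br)c(O)c1OCOC | intermediate
13 | {2-bromo-5-[(2R)-1-{[tert-butyl(dimethyl)silyl]oxy}-2-methylbutyl]-4,6-bis(methoxymethoxy)-3-methylphenoxy}trimethylsilane | CC[C@@H](C)C(O[Si](C)(C)C(C)(C)C)c1c(OCOC)c(C)c(Br)c(O[Si](C)(C)C)c1OCOC | intermediate (not isolated)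
14 | {4-[(2R)-1-{[tert-butyl(dimethyl)silyl]oxy}-2-methylbutyl]-3,5-bis(methoxymethoxy)-6-methyl-2-[(trimethylsilyl)oxy]phenyl}lithium | CC[C@@H](C)C(O[Si](C)(C)C(C)(C)C)c1c(OCOC)c(C)c([Li])c(O[Si](C)(C)C)c1OCOC | intermediate (not isolated)
15 | lithium 3-[(2R)-1-{[tert-butyl(dimethyl)silyl]oxy}-2-methylbutyl]-2,4-bis(methoxymethoxy)-5-methyl-6-(trimethylsilyl)phenolate | CC[C@@H](C)C(O[Si](C)(C)C(C)(C)C)c1c(OCOC)c(C)c([Si](C)(C)C)c(O[Li])c1OCOC | intermediate (not isolated)
16 | 3-[(2R)-1-{[tert-butyl(dimethyl)silyl]oxy}-2-methylbutyl]-2,4-bis(methoxymethoxy)-5-methyl-6-(trimethylsilyl)phenyl trifluoromethanesulfonate | CC[C@@H](C)C(O[Si](C)(C)C(C)(C)C)c1c(OCOC)c(C)c([Si](C)(C)C)c(OS(=O)(=O)C(F)(F)F)c1OCOC | intermediate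
17 | acetic acid | CC(=O)O | starting material
18 | 4-[(2R)-1-{[tert-butyl(dimethyl)silyl]oxy}-2-methylbutyl]-3,5-bis(methoxymethoxy)-6-methyl-1,2-didehydrobenzene (C4≡C5 aryne) | CC[C@@H](C)C(O[Si](C)(C)C(C)(C)C)C1=C(OCOC)C#CC(C)=C1OCOC | intermediate (not isolated)
19 | {6-(acetyloxy)-3-[(2R)-1-{[tert-butyl(dimethyl)silyl]oxy}-2-methylbutyl]-2,4-bis(methoxymethoxy)-5-methylphenyl}cesium | CC[C@@H](C)C(O[Si](C)(C)C(C)(C)C)c1c(OCOC)c(C)c(OC(C)=O)c([Cs])c1OCOC | intermediate (not isolated)
20 | 1-{3-[(2R)-1-{[tert-butyl(dimethyl)silyl]oxy}-2-methylbutyl]-6-hydroxy-2,4-bis(methoxymethoxy)-5-methylphenyl}ethan-1-one | CC[C@@H](C)C(O[Si](C)(C)C(C)(C)C)c1c(OCOC)c(C)c(O)c(C(C)=O)c1OCOC | intermediate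
21 | geranyl bromide, (2E)-1-bromo-3,7-dimethylocta-2,6-diene | CC(C)=CCC/C(C)=C/CBr | starting material
22 | 1-{3-[(2R)-1-{[tert-butyl(dimethyl)silyl]oxy}-2-methylbutyl]-6-{[(2E)-3,7-dimethylocta-2,6-dien-1-yl]oxy}-2,4-bis(methoxymethoxy)-5-methylphenyl}ethan-1-one | CC[C@@H](C)C(O[Si](C)(C)C(C)(C)C)c1c(OCOC)c(C)c(OC/C=C(\C)CCC=C(C)C)c(C(C)=O)c1OCOC | intermediate
23 | 1-{6-{[(2E)-3,7-dimethylocta-2,6-dien-1-yl]oxy}-3-[(2R)-1-hydroxy-2-methylbutyl]-2,4-bis(methoxymethoxy)-5-methylphenyl}ethan-1-one | CC[C@@H](C)C(O)c1c(OCOC)c(C)c(OC/C=C(\C)CCC=C(C)C)c(C(C)=O)c1OCOC | intermediate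
24 | (2R)-1-{3-acetyl-4-{[(2E)-3,7-dimethylocta-2,6-dien-1-yl]oxy}-2,6-bis(methoxymethoxy)-5-methylphenyl}-2-methylbutan-1-one | CC[C@@H](C)C(=O)c1c(OCOC)c(C)c(OC/C=C(\C)CCC=C(C)C)c(C(C)=O)c1OCOC | intermediate
25 | (2R)-1-{3-acetyl-4-{[(2E)-3,7-dimethylocta-2,6-dien-1-yl]oxy}-2,6-dihydroxy-5-methylphenyl}-2-methylbutan-1-one | CC[C@@H](C)C(=O)c1c(O)c(C)c(OC/C=C(\C)CCC=C(C)C)c(C(C)=O)c1O | target

**Count and risks**

Total steps: 13. Longest linear sequence: 12 steps (steps 1, 2 and 4–13, from 1); the branch from 4 is 11 steps.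

Steps most likely to fail:

1. Step 9. The C5 aryl anion may be protonated (by residual acid or by the acetyl methyl group) before the acyl group has shifted, and the hindered silyl ether may erode at 125 °C. Fallback: from 16 the aryne 18 is generated with CsF in MeCN at room temperature with an excess of acetic acid, conditions under which O-arylation followed by protonation is the known outcome, to give 4-[(2R)-1-{[tert-butyl(dimethyl)silyl]oxy}-2-methylbutyl]-3,5-bis(methoxymethoxy)-2-methylphenyl acetate F1. Irradiation of this ester at 254 nm in degassed hexane (photo-Fries rearrangement) should move the acetyl group to the only free ortho position, C5 (the para position C1 is blocked), and return the route at 20.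

2. Step 13. Acid may ionise the allylic C–O bond of the geranyl ether (loss or cyclisation of the terpenyl chain) in competition with acetal cleavage. Fallback: from 24, TMSOTf with 2,2′-bipyridyl in MeCN at 0 °C exchanges both aryl acetals for silyl groups without free protic acid, giving (2R)-1-{3-acetyl-4-{[(2E)-3,7-dimethylocta-2,6-dien-1-yl]oxy}-5-methyl-2,6-bis[(trimethylsilyl)oxy]phenyl}-2-methylbutan-1-one F2. Water at neutral pH then hydrolyses the two O–Si bonds and returns the route at 25.

3. Step 7. The very electron-rich para-alkoxyphenol may be oxidised towards a quinone, or the C3 methyl group brominated, instead of clean ring bromination. Fallback: from 11, silicon is brought to C4 by carbamate-directed metalation instead of halogenation. ClC(O)NEt2 with NaH in THF gives 3-[(2R)-1-{[tert-butyl(dimethyl)silyl]oxy}-2-methylbutyl]-2,4-bis(methoxymethoxy)-5-methylphenyl N,N-diethylcarbamate F3. s-BuLi/TMEDA in THF at −78 °C lithiates the only position ortho to the carbamate, giving {2-[(diethylcarbamoyl)oxy]-4-[(2R)-1-{[tert-butyl(dimethyl)silyl]oxy}-2-methylbutyl]-3,5-bis(methoxymethoxy)-6-methylphenyl}lithium F4, which TMSCl quenches at −78 °C to 3-[(2R)-1-{[tert-butyl(dimethyl)silyl]oxy}-2-methylbutyl]-2,4-bis(methoxymethoxy)-5-methyl-6-(trimethylsilyl)phenyl N,N-diethylcarbamate F5. LiAlH4 in THF at 0 °C → rt removes the carbamate to give 3-[(2R)-1-{[tert-butyl(dimethyl)silyl]oxy}-2-methylbutyl]-2,4-bis(methoxymethoxy)-5-methyl-6-(trimethylsilyl)phenol F6, and NaH with PhNTf2 in THF triflates it, returning the route at 16.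

**Further compounds**

F1 | step 9 | 4-[(2R)-1-{[tert-butyl(dimethyl)silyl]oxy}-2-methylbutyl]-3,5-bis(methoxymethoxy)-2-methylphenyl acetate | CC[C@@H](C)C(O[Si](C)(C)C(C)(C)C)c1c(OCOC)c(C)c(OC(C)=O)cc1OCOC
F2 | step 13 | (2R)-1-{3-acetyl-4-{[(2E)-3,7-dimethylocta-2,6-dien-1-yl]oxy}-5-methyl-2,6-bis[(trimethylsilyl)oxy]phenyl}-2-methylbutan-1-one | CC[C@@H](C)C(=O)c1c(O[Si](C)(C)C)c(C)c(OC/C=C(\C)CCC=C(C)C)c(C(C)=O)c1O[Si](C)(C)C
F3 | step 7 | 3-[(2R)-1-{[tert-butyl(dimethyl)silyl]oxy}-2-methylbutyl]-2,4-bis(methoxymethoxy)-5-methylphenyl N,N-diethylcarbamate | CC[C@@H](C)C(O[Si](C)(C)C(C)(C)C)c1c(OCOC)c(C)cc(OC(=O)N(CC)CC)c1OCOC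
F4 | step 7 | {2-[(diethylcarbamoyl)oxy]-4-[(2R)-1-{[tert-butyl(dimethyl)silyl]oxy}-2-methylbutyl]-3,5-bis(methoxymethoxy)-6-methylphenyl}lithium | CC[C@@H](C)C(O[Si](C)(C)C(C)(C)C)c1c(OCOC)c(C)c([Li])c(OC(=O)N(CC)CC)c1OCOC
F5 | step 7 | 3-[(2R)-1-{[tert-butyl(dimethyl)silyl]oxy}-2-methylbutyl]-2,4-bis(methoxymethoxy)-5-methyl-6-(trimethylsilyl)phenyl N,N-diethylcarbamate | CC[C@@H](C)C(O[Si](C)(C)C(C)(C)C)c1c(OCOC)c(C)c([Si](C)(C)C)c(OC(=O)N(CC)CC)c1OCOC
F6 | step 7 | 3-[(2R)-1-{[tert-butyl(dimethyl)silyl]oxy}-2-methylbutyl]-2,4-bis(methoxymethoxy)-5-methyl-6-(trimethylsilyl)phenol | CC[C@@H](C)C(O[Si](C)(C)C(C)(C)C)c1c(OCOC)c(C)c([Si](C)(C)C)c(O)c1OCOC
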